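Remark: labdane numbering (C1–C20) is used for all bicyclic compounds and for the carbons of the acyclic precursors that become them. The all‑(E) isomer of geranylgeraniol (1) is assumed to be commercially available.

## Analysis of the target

The target 13 is a labdane diterpenoid, (5S,6S,7S,10S)‑6β‑acetoxy‑7α‑(3‑methylbutanoyloxy)labda‑8,13E‑dien‑15‑oic acid. It is a trans‑decalin: ring A (C1–C5, C10) carries the gem‑dimethyl group on C4, and ring B (C5–C10) carries the angular methyl on C10 and a tetrasubstituted C8=C9 alkene with a methyl on C8. C9 bears the chain C11–C12–C13(CH3)=C14–C15O2H, an (E)‑trisubstituted enoic acid.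

There are four stereocentres. C5 (H α) and C10 (CH3 β) define the trans ring fusion and have no function next to them. C6 (acetate β, axial, syn to the axial methyls on C4 and C10) and C7 (isovalerate α, pseudo‑axial) form a trans‑diaxial diester.

Reagents reach ring B from the α face only. C6 must therefore receive hydrogen from that face, so it has to pass through a ketone, and C7 must receive oxygen from that face.

The carbon skeleton is geranylgeranic acid folded twice. The bonds C4–C5 and C9–C10 close rings A and B, and the 13,14‑enoate is the untouched head of the chain. This is the feature that invites a cyclisation copying the biosynthesis.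

Sensitive groups are the allylic secondary ester on C7 (ionisation, elimination to a 6,8‑diene), two different esters on neighbouring carbons, a tetrasubstituted alkene that migrates under acid, and a conjugated acid that must be freed in the presence of both esters.

The hard parts are the quaternary C10 in one absolute configuration without a directing group, the position of the ring B double bond, and the axial 6β‑oxygen on the hindered face.

## Retrosynthetic reasoning

13 to 12: the O–allyl bond of the C15 ester is cut. An allyl ester is the one acid protection that can be removed under neutral conditions without touching the acetate, the isovalerate or the allylic C7–O bond.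

12 to 11 to 10: the two acyl–oxygen bonds are cut, acetyl on O6 last and 3‑methylbutanoyl on O7 before it. In diol 10 the allylic 7α‑hydroxyl is open, while the 6β‑hydroxyl sits under two syn‑axial methyl groups, so the bulkier acyl group goes on first where access is easy. The trans‑diaxial geometry excludes acyl migration.

10 to 9: the C6–H bond is cut, giving a 6‑ketone. Hydride can only come from the α face, which yields exactly the axial 6β‑alcohol. An oxygen electrophile at C6 would give the wrong epimer, which is why C6 is carried as a carbonyl.

9 to 7 (through 8): the C7–O bond is cut. Enone 7 has its double bond at C7–C8. Its extended enolate 8 places the double bond at C8–C9 and takes oxygen at C7 from the α face. One operation thus sets C7, moves the alkene to its final tetrasubstituted position and erases C9, so the configuration at C9 in 7 does not matter.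

7 to 6: the C6=O bond is cut back to the allylic methylene of 6. C6 is allylic only in the 7,8‑olefin, so the route needs this isomer and not the 8,9‑olefin.

6 to 4 (through 5): the bonds C4–C5 and C9–C10 are cut, which opens both rings and leads to the achiral, acyclic tetraene ester 4. The forward reaction has to fold 4 chair–chair, set C5 and C10 (and C9) in one enantiomeric sense, stop after two rings and end with the double bond at C7–C8. The conjugated ester keeps the last alkene out of the cascade, so no protecting group or extra carbon is needed.

4 to 1: the ester C–O bond and the oxidation level at C15 are adjusted. 4 comes from alcohol 1 by two oxidations (2, 3) and O‑allylation.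

## Alternatives that were turned down

Alternative 1: the textbook chiral‑pool route, cutting the C13=C14 bond on a decalin bought ready‑made. (−)‑Sclareol A1 would be degraded in its side chain and dehydrated to the methyl ketone A2 (14,15‑dinorlabd‑8‑en‑13‑one). The forward key step is a Horner–Wadsworth–Emmons olefination of A2 to ethyl labda‑8,13E‑dien‑15‑oate A3. Turned down for three reasons:
- The key step forms no ring and no stereocentre; two carbons are cut off the side chain only to be put back.
- The olefination of a methyl ketone gives an E/Z mixture at C13.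
- A3 is the 8,9‑olefin, in which C6 is not allylic. The C6 oxygen then has to be reached through oxidation at C7 and transposition, several steps more than from 6.

Alternative 2: a Diels–Alder construction of ring B, cutting C7–C8 and C9–C10. The silyloxy diene A4 (from the acetyl‑trimethylcyclohexene of ring A) would react with methyl but‑2‑ynoate A5 to give, after hydrolysis of the enol ether, the keto ester A6 with the 6‑ketone, the 8,9‑alkene and the quaternary C10 in one step. Turned down for three reasons:
- C10 is the only stereocentre the cycloaddition forms, and no reliable enantioselective version exists for a tetrasubstituted diene terminus with an alkynoate, so A6 would be racemic and need resolution.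
- The diene is twisted out of the s‑cis form by the ring methyl groups and the β‑methyl alkynoate is a weak dienophile.
- The whole chain C12–C16 would still have to be grown from the C11 ester in four or more steps, which costs what the key step wins.

Alternative 3: dearomatisation, cutting C1–C10 and C4–C5 so that ring B comes from an arene. The ortho‑quinone monoketal A7 would take the Grignard reagent A8 at C10 in a conjugate addition (Cu(OTf)2 with a chiral carbene ligand). The enol carbon C5 would then close ring A onto the C4 cation of the prenyl terminus, giving A9 with oxygen on both C6 and C7. Turned down for four reasons: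
- The 2,4‑dienone offers two electrophilic sites (C10 by 1,4‑ and C8 by 1,6‑addition), and copper reagents tend to the 1,6 site.
- Enantioselective formation of a quaternary centre on such a dienone is not secured by the substrate.
- A7 is itself a multi‑step target, because a fully substituted arene has to be assembled and oxidised.
- The C7 carbonyl of A9 would later have to be reduced against the steric bias or inverted.
Two separate C–C bond formations, each with its own selectivity problem, replace one cascade.

Key step: step 4

## Route

Step 1
Reactants: 1 (2E,6E,10E)‑geranylgeraniol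
Product: 2 (2E,6E,10E)‑geranylgeranial
Conditions: MnO2 (activated, excess), CH2Cl2, 20 °C
Reagents that add atoms: none
Why: Selective oxidation of the allylic alcohol on MnO2; the isolated trisubstituted alkenes are inert and the 2E geometry should be kept under these neutral conditions.

Step 2
Reactants: 2 (2E,6E,10E)‑geranylgeranial
Product: 3 (2E,6E,10E)‑geranylgeranic acid
Conditions: NaClO2, NaH2PO4, 2‑methylbut‑2‑ene, t‑BuOH/H2O, 0 → 20 °C
Reagents that add atoms: sodium chlorite, [Na+].[O-]Cl=O
Why: Pinnick oxidation of the enal; the alkene scavenger takes up the hypochlorous acid so that the three electron‑rich chain alkenes are not chlorinated, and the enal geometry is not disturbed.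

Step 3
Reactants: 3 (2E,6E,10E)‑geranylgeranic acid
Product: 4 allyl (2E,6E,10E)‑geranylgeranoate
Conditions: allyl bromide, K2CO3, DMF, 20 °C
Reagents that add atoms: allyl bromide, C=CCBr
Why: SN2 O‑alkylation of the carboxylate; the allyl ester survives acid, base, oxidant and hydride in steps 4–9 and is the only ester that can be removed at the end without touching the acetate and isovalerate.

Step 4
Reactants: 4 allyl (2E,6E,10E)‑geranylgeranoate
Product: 6 allyl labda‑7,13E‑dien‑15‑oate (5α‑H; 9α‑H; 10β‑CH3; trans‑decalin), via tertiary C8 cation 5 (not isolated)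
Conditions: confined chiral imidodiphosphorimidate Brønsted acid (5 mol%, the antipode that leads to the 5S,10S series), (CF3)3COH, 0 °C; then Et3N
Reagents that add atoms: none
Why: The chiral acid protonates the terminal alkene of 4 at C3; the C4 cation is attacked by C5 of the middle (E)‑alkene and the resulting C10 cation by C9 of the next (E)‑alkene, so the σ‑bonds C4–C5 and C9–C10 and rings A and B form in one cascade that ends at cation 5. Both closures are 6‑endo‑trig cation–olefin additions through a chair–chair fold, with anti addition across each (E)‑alkene. The catalyst pocket selects one of the two enantiomeric folds when C5 bonds to C4, which fixes C5; the (E) geometry of the middle alkene then places the C10 methyl anti to H‑5 (trans‑decalin), and that of the third alkene places H‑9 axial and the side chain equatorial, so only one event needs catalyst control. The closest known reaction type is the enantioselective proton‑initiated bicyclisation of (E,E)‑homofarnesyl substrates to trans‑decalins, with acids of this class in fluorinated alcohols or with SnCl4–binaphthol Brønsted acids. The cascade must stop after two rings: the 13,14‑alkene is conjugated with the ester and too electron‑poor to add to cation 5, and the ester oxygen could only close an eight‑membered ring. Cation 5 must lose the axial 7α‑hydrogen, the least hindered proton aligned with the empty orbital, to give the 7,8‑alkene; the C9 methine is shielded by C10 and the chain, and any exocyclic olefin formed alongside is expected to move into the ring under the same acid. Low temperature and the non‑nucleophilic alcohol should keep cation 5 from hydride or methyl shifts and from solvent capture.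

Step 5
Reactants: 6 allyl labda‑7,13E‑dien‑15‑oate
Product: 7 allyl 6‑oxolabda‑7,13E‑dien‑15‑oate (5α‑H; 9α‑H; 10β‑CH3)
Conditions: CrO3, 3,5‑dimethylpyrazole, CH2Cl2, −20 °C
Reagents that add atoms: chromium trioxide, O=[Cr](=O)=O
Why: Allylic oxidation by the hexavalent chromium–pyrazole complex at C6, the only allylic methylene of the 7,8‑alkene, as in the conversion of 7‑ene sterols into 7‑en‑6‑ones. The tertiary C9–H is shielded by C10, and the enoate and allyl ester alkenes are electron‑poor.

Step 6
Reactants: 7 allyl 6‑oxolabda‑7,13E‑dien‑15‑oate
Product: 9 allyl 7α‑hydroxy‑6‑oxolabda‑8,13E‑dien‑15‑oate (5α‑H; 10β‑CH3), via potassium dienolate 8 (not isolated)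
Conditions: KN(SiMe3)2 (0.95 equiv), THF, −78 → 0 °C, then −78 °C; 2‑(phenylsulfonyl)‑3‑phenyloxaziridine; AcOH
Reagents that add atoms: 2‑(phenylsulfonyl)‑3‑phenyloxaziridine, O1C(c2ccccc2)N1S(=O)(=O)c1ccccc1; potassium bis(trimethylsilyl)amide (potassium of 8 only), [K+].C[Si](C)(C)[N-][Si](C)(C)C
Why: A slight deficit of base lets the enolates equilibrate by proton transfer to the linear endocyclic dienolate 8 (C6=C7, C8=C9), the counterpart of the most stable, tetrasubstituted ring B olefin. The N‑sulfonyloxaziridine then transfers oxygen to the α‑carbon C7 from the α face, anti to the axial C10 methyl; the γ‑carbon C9 is fully substituted and blocked. This deconjugative α‑hydroxylation of an extended enolate sets C7 (7α‑OH), fixes the double bond at C8–C9 and erases C9 in one step.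

Step 7
Reactants: 9 allyl 7α‑hydroxy‑6‑oxolabda‑8,13E‑dien‑15‑oate
Product: 10 allyl 6β,7α‑dihydroxylabda‑8,13E‑dien‑15‑oate (5α‑H; 10β‑CH3)
Conditions: NaBH4, CeCl3·7H2O, MeOH, −78 °C
Reagents that add atoms: none
Why: Luche‑type 1,2‑reduction; the β face of C6 is closed by the syn‑axial methyls on C4 and C10, so hydride enters from the α face and gives the axial 6β‑alcohol, trans‑diaxial to the 7α‑hydroxyl. The cold, nearly neutral medium should prevent enolisation of the α‑ketol; both esters are inert.

Step 8
Reactants: 10 allyl 6β,7α‑dihydroxylabda‑8,13E‑dien‑15‑oate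
Product: 11 allyl 6β‑hydroxy‑7α‑(3‑methylbutanoyloxy)labda‑8,13E‑dien‑15‑oate
Conditions: (i‑PrCH2CO)2O (1.2 equiv), pyridine, DMAP (cat.), CH2Cl2, 0 °C
Reagents that add atoms: 3‑methylbutanoic anhydride, CC(C)CC(=O)OC(=O)CC(C)C
Why: DMAP‑catalysed acylation discriminates by access: the allylic 7α‑hydroxyl has only H‑5 as a syn‑axial neighbour, while the 6β‑hydroxyl lies under two axial methyl groups. The trans‑diaxial arrangement excludes later acyl migration.

Step 9
Reactants: 11 allyl 6β‑hydroxy‑7α‑(3‑methylbutanoyloxy)labda‑8,13E‑dien‑15‑oate
Product: 12 allyl 6β‑acetoxy‑7α‑(3‑methylbutanoyloxy)labda‑8,13E‑dien‑15‑oate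
Conditions: Ac2O, Et3N, DMAP (1 equiv), CH2Cl2, 40 °C
Reagents that add atoms: acetic anhydride, CC(=O)OC(C)=O
Why: The small acetyl group is delivered to the hindered axial 6β‑hydroxyl by the N‑acetylpyridinium ion under forcing nucleophilic catalysis. The amine medium does not ionise the allylic C7 ester, and no acyl exchange is possible between trans‑diaxial oxygens.

Step 10
Reactants: 12 allyl 6β‑acetoxy‑7α‑(3‑methylbutanoyloxy)labda‑8,13E‑dien‑15‑oate
Product: 13 (5S,6S,7S,10S)‑6β‑acetoxy‑7α‑(3‑methylbutanoyloxy)labda‑8,13E‑dien‑15‑oic acid (target)
Conditions: Pd(PPh3)4 (5 mol%), morpholine, THF, 20 °C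
Reagents that add atoms: none
Why: Tsuji–Trost deallylation: zerovalent palladium ionises the unhindered allyl ester and morpholine captures the allyl group under neutral conditions that leave acetate and isovalerate intact. The secondary allylic ester on C7 should not ionise, because the metal would have to reach the tetrasubstituted 8,9‑alkene from the β face, which is blocked by the C10 methyl and the 6β‑acetate.

## Compound list

1 | (2E,6E,10E)‑geranylgeraniol | CC(C)=CCC/C(C)=C/CC/C(C)=C/CC/C(C)=C/CO | starting material
2 | (2E,6E,10E)‑geranylgeranial | CC(C)=CCC/C(C)=C/CC/C(C)=C/CC/C(C)=C/C=O | intermediate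
3 | (2E,6E,10E)‑geranylgeranic acid | CC(C)=CCC/C(C)=C/CC/C(C)=C/CC/C(C)=C/C(=O)O | intermediate
4 | allyl (2E,6E,10E)‑geranylgeranoate | CC(C)=CCC/C(C)=C/CC/C(C)=C/CC/C(C)=C/C(=O)OCC=C | intermediate
5 | tertiary C8 cation of the bicyclic allyl ester (5α‑H, 9α‑H, 10β‑CH3), not isolated | C1C[C+](C)[C@H](CC/C(C)=C/C(=O)OCC=C)[C@@]2(C)CCCC(C)(C)[C@H]12 | intermediate
6 | allyl labda‑7,13E‑dien‑15‑oate (5α‑H, 9α‑H, 10β‑CH3) | C1C=C(C)[C@H](CC/C(C)=C/C(=O)OCC=C)[C@@]2(C)CCCC(C)(C)[C@H]12 | intermediate
7 | allyl 6‑oxolabda‑7,13E‑dien‑15‑oate (5α‑H, 9α‑H, 10β‑CH3) | O=C1C=C(C)[C@H](CC/C(C)=C/C(=O)OCC=C)[C@@]2(C)CCCC(C)(C)[C@H]12 | intermediate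
8 | potassium dienolate of 7 (6‑oxido‑6,8‑diene; 5α‑H, 10β‑CH3), not isolated | [K+].[O-]C1=CC(C)=C(CC/C(C)=C/C(=O)OCC=C)[C@@]2(C)CCCC(C)(C)[C@H]12 | intermediate
9 | allyl 7α‑hydroxy‑6‑oxolabda‑8,13E‑dien‑15‑oate (5α‑H, 10β‑CH3) | O=C1[C@@H](O)C(C)=C(CC/C(C)=C/C(=O)OCC=C)[C@@]2(C)CCCC(C)(C)[C@H]12 | intermediate
10 | allyl 6β,7α‑dihydroxylabda‑8,13E‑dien‑15‑oate | O[C@@H]1[C@@H](O)C(C)=C(CC/C(C)=C/C(=O)OCC=C)[C@@]2(C)CCCC(C)(C)[C@H]12 | intermediate
11 | allyl 6β‑hydroxy‑7α‑(3‑methylbutanoyloxy)labda‑8,13E‑dien‑15‑oate | O[C@@H]1[C@@H](OC(=O)CC(C)C)C(C)=C(CC/C(C)=C/C(=O)OCC=C)[C@@]2(C)CCCC(C)(C)[C@H]12 | intermediate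
12 | allyl 6β‑acetoxy‑7α‑(3‑methylbutanoyloxy)labda‑8,13E‑dien‑15‑oate | CC(=O)O[C@@H]1[C@@H](OC(=O)CC(C)C)C(C)=C(CC/C(C)=C/C(=O)OCC=C)[C@@]2(C)CCCC(C)(C)[C@H]12 | intermediate
13 | (5S,6S,7S,10S)‑6β‑acetoxy‑7α‑(3‑methylbutanoyloxy)labda‑8,13E‑dien‑15‑oic acid | CC(=O)O[C@@H]1[C@@H](OC(=O)CC(C)C)C(C)=C(CC/C(C)=C/C(=O)O)[C@@]2(C)CCCC(C)(C)[C@H]12 | target

## Step count and least certain steps

Total step count: 10. Longest linear sequence: 10 steps (1 to 13).

Step 4 (key step). The most likely failure is loss of regiocontrol when cation 5 is deprotonated, together with acid‑induced drift of the first‑formed olefin toward the tetrasubstituted 8,9‑position, which is the thermodynamic sink. An incomplete second ring closure and a lower enantioselectivity than with oxygen‑terminated substrates are secondary concerns.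

Step 6. Proton transfer may stop at the cross‑conjugated C5 enolate or at the exocyclic dienolate from the C8 methyl group, or oxygen transfer may be diverted to C9 or to the β face. The kinetic acidities of the three sites are close and only the equilibrium favours 8.

Fallback, starting from 7: the enol derivative is isolated and oxidised with a reagent that is sensitive to hindrance. Silylation under equilibrating conditions (Me3SiCl, NaI, Et3N, MeCN) gives the trimethylsilyl dienol ether, allyl 6‑(trimethylsilyloxy)labda‑6,8,13E‑trien‑15‑oate F1, which can be purified from regioisomers. OsO4 (cat.) with N‑methylmorpholine N‑oxide in aqueous acetone then dihydroxylates the electron‑rich enol ether double bond from the α face, while the tetrasubstituted 8,9‑alkene is too hindered to react. Collapse of the osmate ester returns the material at 9.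

Step 9. Acetyl transfer to the 6β‑hydroxyl, which sits under two syn‑axial methyl groups, may be too slow, and prolonged forcing may start ionisation or elimination of the allylic C7 ester toward the 6,8‑diene.

Fallback, starting from 9: the acetate is put on a metal alkoxide at the moment it is formed. The only hydroxyl of 9 is acylated with 3‑methylbutanoic anhydride and DMAP to the keto ester, allyl 7α‑(3‑methylbutanoyloxy)‑6‑oxolabda‑8,13E‑dien‑15‑oate F2. Reduction with LiBH(s‑Bu)3 in THF at −78 °C, again from the α face, gives the lithium 6β‑alkoxide F3, which is trapped in the same flask with acetic anhydride. This reductive acetylation returns the material at 12.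

## Further compounds

F1 | step 6 | allyl 6‑(trimethylsilyloxy)labda‑6,8,13E‑trien‑15‑oate | C[Si](C)(C)OC1=CC(C)=C(CC/C(C)=C/C(=O)OCC=C)[C@@]2(C)CCCC(C)(C)[C@H]12
F2 | step 9 | allyl 7α‑(3‑methylbutanoyloxy)‑6‑oxolabda‑8,13E‑dien‑15‑oate | O=C1[C@@H](OC(=O)CC(C)C)C(C)=C(CC/C(C)=C/C(=O)OCC=C)[C@@]2(C)CCCC(C)(C)[C@H]12
F3 | step 9 | lithium 6β‑alkoxide of allyl 6β‑hydroxy‑7α‑(3‑methylbutanoyloxy)labda‑8,13E‑dien‑15‑oate | [Li+].[O-][C@@H]1[C@@H](OC(=O)CC(C)C)C(C)=C(CC/C(C)=C/C(=O)OCC=C)[C@@]2(C)CCCC(C)(C)[C@H]12
A1 | alternative 1 | (−)‑sclareol, (13R)‑labd‑14‑ene‑8α,13‑diol | C1C[C@@](C)(O)[C@H](CC[C@@](C)(O)C=C)[C@@]2(C)CCCC(C)(C)[C@H]12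
A2 | alternative 1 | 14,15‑dinorlabd‑8‑en‑13‑one | C1CC(C)=C(CCC(C)=O)[C@@]2(C)CCCC(C)(C)[C@H]12
A3 | alternative 1 | ethyl labda‑8,13E‑dien‑15‑oate | C1CC(C)=C(CC/C(C)=C/C(=O)OCC)[C@@]2(C)CCCC(C)(C)[C@H]12
A4 | alternative 2 | tert‑butyldimethyl{[1‑(2,6,6‑trimethylcyclohex‑1‑en‑1‑yl)ethenyl]oxy}silane | C=C(O[Si](C)(C)C(C)(C)C)C1=C(C)CCCC1(C)C
A5 | alternative 2 | methyl but‑2‑ynoate | CC#CC(=O)OC
A6 | alternative 2 | methyl 6‑oxodrim‑8‑en‑11‑oate (racemic; one enantiomer drawn) | O=C1CC(C)=C(C(=O)OC)[C@@]2(C)CCCC(C)(C)[C@H]12
A7 | alternative 3 | allyl (2E)‑5‑(5,5‑dimethoxy‑2,6‑dimethyl‑4‑oxocyclohexa‑1,2‑dien‑1‑yl... written as ring: 6,6‑dimethoxy‑3,5‑dimethyl‑1‑oxocyclohexa‑2,4‑dien‑4‑yl)‑3‑methylpent‑2‑enoate | O=C1C=C(C)C(CC/C(C)=C/C(=O)OCC=C)=C(C)C1(OC)OC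
A8 | alternative 3 | 4‑methylpent‑3‑enylmagnesium bromide | CC(C)=CCC[Mg]Br
A9 | alternative 3 | allyl 7,7‑dimethoxy‑6‑oxolabda‑8,13E‑dien‑15‑oate | O=C1C(OC)(OC)C(C)=C(CC/C(C)=C/C(=O)OCC=C)[C@@]2(C)CCCC(C)(C)[C@H]12
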